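**Retrosynthetic overview**

1. Last step: the C6–C7 bond (geranylgeranyl C1–C10) and the O–C11 bond are opened together. As in the cyclase, an olefin attacks an electrophilic C1 (here an aldehyde) and oxygen captures the C11 cation, so ring B (cycloheptane) and ring C (oxolane) close in one cationic cascade from a monocyclic cyclopentenyl aldehyde.
2. The C14 hydroxyl and C15 acetate of that aldehyde come from a C14–C15 epoxide opened by acetic acid. The trans-2-methylcyclopent-2-ene carbaldehyde comes from the conjugated enal by deconjugation.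
3. Ring A (cyclopentene) comes from ring contraction of a limonene-1,2-diol unit (periodate cleavage, aldol condensation). The limonene C3–C4 bond is the C5–C1 bond (geranylgeranyl C2–C6).
4. C8–C9 bond: allylic lithiation of (1S,2S,4R)-limonene-1,2-diol and alkylation with (R)-6,7-epoxyneryl chloride (from nerol by Appel chlorination and Shi epoxidation).
5. Order of ring formation: ring A first; rings B and C together in the final step.

Assumption: locants C1–C15 are those of the dictyol skeleton (C1/C5 ring fusion, C6 carbinol, C7, methylidene on C10, oxolane carbons C11–C14, acetoxy-bearing C15); diol 4 and the Shi ketone are taken as purchasable.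

**Route**

Step 1
Reactants: 1 nerol
Product: 2 neryl chloride
Conditions: PPh3, CCl4, 70 °C
Reagents that add atoms: carbon tetrachloride ClC(Cl)(Cl)Cl
Why: Appel reaction, in which chloride displaces the alkoxyphosphonium group by SN2 at the primary allylic carbon under neutral conditions, so there is no allylic transposition and the Z olefin is kept (no stereocentre formed).

Step 2
Reactants: 2 neryl chloride
Product: 3 (R)-6,7-epoxyneryl chloride
Conditions: 1,2:4,5-di-O-isopropylidene-β-D-erythro-2,3-hexodiulo-2,6-pyranose (Shi ketone, 30 mol %), KHSO5 (as 2KHSO5·KHSO4·K2SO4), K2CO3, n-Bu4NHSO4 (cat.), MeCN/dimethoxymethane/aq. Na2B4O7 buffer, 0 °C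
Reagents that add atoms: potassium peroxymonosulfate KHSO5 [K+].[O-]S(=O)(=O)OO
Why: Shi asymmetric epoxidation, in which the chiral dioxirane attacks only the electron-rich distal olefin (the 2,3-olefin is deactivated by the allylic chloride) through the spiro transition state, which for R–CH=CMe2 olefins with the D-fructose-derived ketone gives the (R)-epoxide that becomes C14.

Step 3
Reactants: 4 (1S,2S,4R)-limonene-1,2-diol; 3 (R)-6,7-epoxyneryl chloride
Product: 6 (1S,2S,4R)-4-{(5Z)-8-[(2R)-3,3-dimethyloxiran-2-yl]-6-methylocta-1,5-dien-2-yl}-1-methylcyclohexane-1,2-diol, via trilithiated diol 5 (not isolated)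
Conditions: n-BuLi (3.3 equiv), N,N,N′,N′-tetramethylethylenediamine (3.3 equiv), hexane, 0 °C → rt; then 3, THF, −78 → −20 °C; H2O
Reagents that add atoms: none
Why: Allylic metalation of the isopropenyl methyl group (as in the n-BuLi/TMEDA lithiation of limonene, after both hydroxyls have become lithium alkoxides) followed by SN2 alkylation of the symmetric allyl anion by the primary allylic chloride, which forms the C8–C9 bond, keeps the Z olefin and the epoxide, and creates no stereocentre.

Step 4
Reactants: 6 coupled epoxy diol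
Product: 7 (3R)-3-{(5Z)-8-[(2R)-3,3-dimethyloxiran-2-yl]-6-methylocta-1,5-dien-2-yl}-6-oxoheptanal
Conditions: NaIO4, NaHCO3, THF/H2O, 0 °C → rt
Reagents that add atoms: none
Why: Malaprade glycol cleavage through the cyclic periodate ester gives the methyl ketone and the aldehyde without touching the olefins or the buffered epoxide, and the stereocentre (future C1) is not enolisable.

Step 5
Reactants: 7 keto aldehyde
Product: 8 (5S)-5-{(5Z)-8-[(2R)-3,3-dimethyloxiran-2-yl]-6-methylocta-1,5-dien-2-yl}-2-methylcyclopent-1-ene-1-carbaldehyde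
Conditions: piperidine (20 mol %), AcOH (20 mol %), 4 Å molecular sieves, toluene, 40 °C
Reagents that add atoms: none
Why: Intramolecular aldol condensation through the piperidine enamine of the aldehyde (the Wolinsky ring contraction of cleaved limonene), which adds to the methyl ketone and dehydrates to the conjugated cyclopentene carbaldehyde while C1 is untouched.

Step 6
Reactants: 8 conjugated enal
Product: 11 (1S,5R)-5-{(5Z)-8-[(2R)-3,3-dimethyloxiran-2-yl]-6-methylocta-1,5-dien-2-yl}-2-methylcyclopent-2-ene-1-carbaldehyde, via potassium dienolate 9 (not isolated), via cis aldehyde 10 (not isolated)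
Conditions: KOt-Bu, THF, −20 °C; inverse quench into AcOH/THF, −78 °C; then 1,8-diazabicyclo[5.4.0]undec-7-ene (5 mol %), CH2Cl2, −20 °C
Reagents that add atoms: none
Why: Deconjugative protonation, in which the thermodynamic potassium dienolate (ring γ-deprotonation, as in the β- to α-cyclocitral isomerisation) is protonated kinetically at the α-carbon to place the olefin at C3=C4, and the kinetically favoured cis aldehyde is then equilibrated by base-catalysed enolisation to the more stable trans isomer, which sets C5 (S) trans to the C1 substituent.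

Step 7
Reactants: 11 trans epoxy aldehyde
Product: 12 (3R,6Z)-10-[(1R,5S)-5-formyl-4-methylcyclopent-3-en-1-yl]-3-hydroxy-2,6-dimethylundeca-6,10-dien-2-yl acetate
Conditions: AcOH, NaOAc, 35 °C
Reagents that add atoms: acetic acid CC(=O)O
Why: Acid-mediated Markovnikov acetolysis of the trisubstituted epoxide, in which acetic acid opens the protonated oxirane at the tertiary carbon C15 with SN1-like character, so the C14–O bond and its (R) configuration are untouched and the tertiary acetate is installed next to a free secondary hydroxyl.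

Step 8
Reactants: 12 hydroxy acetate aldehyde
Product: 13 2-{(2R,5S)-5-[(3aS,4S,5R,8aR)-4-hydroxy-3-methyl-8-methylidene-1,3a,4,5,6,7,8,8a-octahydroazulen-5-yl]-5-methyloxolan-2-yl}propan-2-yl acetate
Conditions: Sc(OTf)3 (10 mol %), 4 Å molecular sieves, CH2Cl2, −78 → −30 °C; aq. NaHCO3
Reagents that add atoms: none
Why: Proposed new method: Sc(OTf)3 activates the aldehyde (geranylgeranyl C1) for a Prins-type attack by the less substituted carbon C7 of the (Z)-C7=C11 olefin, the tertiary C11 cation is trapped 5-exo by the C14 hydroxyl anti to the new C6–C7 bond (so the Z geometry becomes the 7R,11S pair), C6 becomes S because the scandium-bound oxygen stays pseudo-equatorial (C=O eclipsed with C5–H) while C7 adds from the C1 side, and C7 is expected from a twist-chair transition state that keeps C11 anti to C5 and gauche to the C6–O bond (hydroxyl and side chain cis); the closest known chemistry is the Sc(OTf)3- or alkylaluminium chloride-promoted intramolecular Prins/carbonyl-ene cyclisation of unsaturated aldehydes (citronellal to isopulegol) combined with hydroxyl-terminated cation–olefin cyclisation (homofarnesol to ambroxide type).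

**Compound list**

1 | nerol, (2Z)-3,7-dimethylocta-2,6-dien-1-ol | CC(C)=CCC/C(C)=C\CO | starting material
2 | neryl chloride, (2Z)-1-chloro-3,7-dimethylocta-2,6-diene | CC(C)=CCC/C(C)=C\CCl | intermediate
3 | (R)-6,7-epoxyneryl chloride, (3R)-3-[(3Z)-5-chloro-3-methylpent-3-en-1-yl]-2,2-dimethyloxirane | CC1(C)O[C@@H]1CC/C(C)=C\CCl | intermediate
4 | (1S,2S,4R)-limonene-1,2-diol, (1S,2S,4R)-1-methyl-4-(prop-1-en-2-yl)cyclohexane-1,2-diol | CC(=C)[C@@H]1CC[C@](C)(O)[C@@H](O)C1 | starting material
5 | trilithiated diol (dilithium alkoxide of 4, lithiated at the isopropenyl methyl carbon) | [Li]CC(=C)[C@@H]1CC[C@](C)(O[Li])[C@@H](O[Li])C1 | intermediate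
6 | (1S,2S,4R)-4-{(5Z)-8-[(2R)-3,3-dimethyloxiran-2-yl]-6-methylocta-1,5-dien-2-yl}-1-methylcyclohexane-1,2-diol | C=C(CC/C=C(C)\CC[C@H]1OC1(C)C)[C@@H]1CC[C@](C)(O)[C@@H](O)C1 | intermediate
7 | (3R)-3-{(5Z)-8-[(2R)-3,3-dimethyloxiran-2-yl]-6-methylocta-1,5-dien-2-yl}-6-oxoheptanal | C=C(CC/C=C(C)\CC[C@H]1OC1(C)C)[C@@H](CC=O)CCC(C)=O | intermediate
8 | (5S)-5-{(5Z)-8-[(2R)-3,3-dimethyloxiran-2-yl]-6-methylocta-1,5-dien-2-yl}-2-methylcyclopent-1-ene-1-carbaldehyde | C=C(CC/C=C(C)\CC[C@H]1OC1(C)C)[C@H]1C(C=O)=C(C)CC1 | intermediate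
9 | potassium dienolate of 8 (enolate C6=C5, ring olefin at C3=C4) | C=C(CC/C=C(C)\CC[C@H]1OC1(C)C)[C@@H]1CC=C(C)C1=CO[K] | intermediate
10 | (1R,5R)-5-{(5Z)-8-[(2R)-3,3-dimethyloxiran-2-yl]-6-methylocta-1,5-dien-2-yl}-2-methylcyclopent-2-ene-1-carbaldehyde (cis) | C=C(CC/C=C(C)\CC[C@H]1OC1(C)C)[C@@H]1CC=C(C)[C@@H]1C=O | intermediate
11 | (1S,5R)-5-{(5Z)-8-[(2R)-3,3-dimethyloxiran-2-yl]-6-methylocta-1,5-dien-2-yl}-2-methylcyclopent-2-ene-1-carbaldehyde (trans) | C=C(CC/C=C(C)\CC[C@H]1OC1(C)C)[C@@H]1CC=C(C)[C@H]1C=O | intermediate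
12 | (3R,6Z)-10-[(1R,5S)-5-formyl-4-methylcyclopent-3-en-1-yl]-3-hydroxy-2,6-dimethylundeca-6,10-dien-2-yl acetate | C=C(CC/C=C(C)\CC[C@@H](O)C(C)(C)OC(C)=O)[C@@H]1CC=C(C)[C@H]1C=O | intermediate
13 | 2-{(2R,5S)-5-[(3aS,4S,5R,8aR)-4-hydroxy-3-methyl-8-methylidene-1,3a,4,5,6,7,8,8a-octahydroazulen-5-yl]-5-methyloxolan-2-yl}propan-2-yl acetate | C=C1CC[C@@H]([C@]2(C)CC[C@H](C(C)(C)OC(C)=O)O2)[C@@H](O)[C@@H]2C(C)=CC[C@@H]12 | target

**Step count and risks**

Total steps: 8. Longest linear sequence: 8 steps (1 → 2 → 3 → 6 → 7 → 8 → 11 → 12 → 13); diol 4 is used as bought.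

Steps most likely to fail:

Step 8 (cascade). The seven-membered Prins closure may stop at the carbonyl-ene stage, or may close with the other olefin face at C7; the face selectivity at C7 is the least secure prediction in the route. Fallback: setting out from 12, the two ring closures are separated and C11 is set by substrate control instead of by anti addition. Me2AlCl (2.2 equiv, CH2Cl2, −78 °C) is used to stop at the carbonyl-ene product, the ene alcohol F1 (C6–OH, C7–H, exocyclic methylene on C11, C14–OH free). AgOTf (10 mol %, 1,2-dichloroethane, 40 °C) then adds the C14 hydroxyl to the C11 methylene (Markovnikov, 5-exo; attack anti to C6 in the H7-eclipsed conformer gives 11S), and the route is rejoined at 13.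

Step 6 (deconjugation). The dienolate may form towards the methyl group (exocyclic olefin), the cis aldehyde may resist equilibration, or the aldehyde may slip back into conjugation. Fallback: setting out from 7, the C5 centre is fixed before the ring olefin exists. L-Proline-catalysed aldol addition without dehydration (DMSO, rt) gives the trans β-hydroxy aldehyde F2 (C4–OH cis to H5). AcOH/NaOAc as in step 7 gives the hydroxy acetate F3. The Sc(OTf)3 cascade of step 8 gives the 4,6-diol F4. Ac2O/pyridine acetylates only the secondary C6 hydroxyl, giving the monoacetylated diol F5. SOCl2/pyridine (−30 °C) removes the tertiary C4 hydroxyl by anti elimination, which cannot use H5 (syn to the leaving group) and so gives mainly the C3=C4 olefin, the 6-O-acetyl compound F6. K2CO3/MeOH at 0 °C cleaves the secondary acetate faster than the tertiary one, and the route is rejoined at 13.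

Step 3 (polyanion metalation). The dilithium alkoxide may be too insoluble to be lithiated cleanly, or the alkoxides may attack the allylic chloride. Fallback: setting out from 4, the polyanion is avoided by a protecting-group detour. TESOTf/2,6-lutidine gives the bis(triethylsilyl) ether F7. Its single allyl anion (sec-BuLi/TMEDA, −78 → 0 °C) is alkylated with 3 to give the coupled bis-silyl ether F8. n-Bu4NF (THF, rt) removes both silyl groups, and the route is rejoined at 6.

**Further compounds**

F1 | step 8 | ene alcohol (13 without the O–C11 bond: exocyclic methylene on C11, free C14–OH, same spatial arrangement at C1, C5, C6, C7 and C14) | C=C1CC[C@@H](C(=C)CC[C@@H](O)C(C)(C)OC(C)=O)[C@@H](O)[C@@H]2C(C)=CC[C@@H]12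
F2 | step 6 | trans β-hydroxy aldehyde (aldol adduct of 7: 2-hydroxy-2-methylcyclopentane-1-carbaldehyde with C4–OH cis to H5 and CHO trans to the C1 side chain, epoxide intact) | C=C(CC/C=C(C)\CC[C@H]1OC1(C)C)[C@@H]1CC[C@](C)(O)[C@H]1C=O
F3 | step 6 | hydroxy acetate of F2 (C14–OH, C15–OAc) | C=C(CC/C=C(C)\CC[C@@H](O)C(C)(C)OC(C)=O)[C@@H]1CC[C@](C)(O)[C@H]1C=O
F4 | step 6 | 4,6-diol (13 with C3–C4 saturated and a tertiary C4–OH cis to H5) | C=C1CC[C@@H]([C@]2(C)CC[C@H](C(C)(C)OC(C)=O)O2)[C@@H](O)[C@@H]2[C@@](C)(O)CC[C@@H]12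
F5 | step 6 | 6-O-acetyl derivative of F4 | C=C1CC[C@@H]([C@]2(C)CC[C@H](C(C)(C)OC(C)=O)O2)[C@@H](OC(C)=O)[C@@H]2[C@@](C)(O)CC[C@@H]12
F6 | step 6 | 6-O-acetyl derivative of 13 | C=C1CC[C@@H]([C@]2(C)CC[C@H](C(C)(C)OC(C)=O)O2)[C@@H](OC(C)=O)[C@@H]2C(C)=CC[C@@H]12
F7 | step 3 | (1S,2S,4R)-1-methyl-4-(prop-1-en-2-yl)-1,2-bis(triethylsilyloxy)cyclohexane | CC(=C)[C@@H]1CC[C@](C)(O[Si](CC)(CC)CC)[C@@H](O[Si](CC)(CC)CC)C1
F8 | step 3 | bis(triethylsilyl) ether of 6 | C=C(CC/C=C(C)\CC[C@H]1OC1(C)C)[C@@H]1CC[C@](C)(O[Si](CC)(CC)CC)[C@@H](O[Si](CC)(CC)CC)C1
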